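## Structural features

The target is a C20 ent-gibberellane in which cyclohexane ring A and cyclopentane ring B are trans-fused at C5–C10, ring B is cis-fused to ring C at C8–C9, and the C15–C16 bridge from C8 to C13 makes rings C and D a bicyclo[3.2.1]octane. Three carboxyl groups sit on C4 (C19), C6 (C7) and C10 (C20), with C19 and C20 1,3-diaxial on ring A. There are seven stereocentres (C4, C5, C6, C8, C9, C10, C13), six of them contiguous around ring B, and C4, C8 and C10 are quaternary. The bridgehead 13-hydroxyl is tertiary and allylic to the exocyclic C16=C17 alkene, so the array does not tolerate strong acid, hydrogenation or hydrogenolysis. A free C20 alcohol beside a C19 ester would lactonise, and C6 is the one epimerisable centre. The real difficulty is the crowded C8–C9–C10 triad with the correct sense between C20 and ring C, followed by the trans A/B fusion at C5. The key step exploits that C10 is para to C3 in ring A and bonded to C9, while C9 is β to C12 in ring C, so that a ring A phenol (oxygen on C3, C19 ester on C4, C20 on C10) can add through C10 to a ring C enone (C9=C11–C12=O) and close ring B.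

## Logic of the disconnections

37 ⇐ 36. Only the two ester O–CH3 bonds (C7, C19) are cut. This keeps both acids masked to the end. The forward step must cleave a very hindered axial ester, so it attacks at methyl and not at the carbonyl.

36 ⇐ 33 (through 34 and 35). C20 is taken back from the acid to a protected primary alcohol. A carboxyl or aldehyde on C10 would not survive the dienone stage, and the arene needs an alkoxymethyl group at that carbon. The forward steps must unmask and oxidise C20 without acid, without hydrogen and without lactonisation onto C19.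

33 ⇐ 32. The C13–C16 bond is cut. Ring D, the tertiary carbinol and the exocyclic alkene are traded for a C13 ketone and a propargyl arm on C8. The forward step needs C13 to be the only ketone and needs a one-electron reductant that spares two esters.

32 ⇐ 30 (through 31). No skeletal bond is cut. The C13 carbonyl is hidden as a dioxolane, the alkyne terminus as C–SiMe3, and C6 is returned to the epimer that the earlier steps need. One basic and one acidic treatment must undo all three.

30 ⇐ 28 (through 29). The C–O bonds at C3 and C12 are restored. Both carbonyls are needed earlier (C3 as the phenol oxygen, C12 as the Michael activator) and both leave by one operation. The forward reduction must work at a ketone flanked by quaternary C4.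

28 ⇐ 26 (through 27). The C4–C18 bond is cut and the C1=C2 and C4=C5 unsaturation is restored. The vinylogous β-keto ester of 26 is the handle that accepts hydride at C5 and methyl at C4. The forward steps must deliver both from the face opposite C20.

26 ⇐ 25. The C9–C10 bond is cut, which opens ring B and rearomatises ring A. Two stereocentres (C9, C10) and one ring are exchanged for two flat rings joined by one bond. The forward step must choose para carbon over oxygen and one face of the arene.

25 ⇐ 19 + 6 (through 22 and 24). The C5–C6 bond is cut between an aryl bromide carbon and an ester α-carbon. The molecule falls into a ring A piece and a ring C piece of similar size. The forward coupling must join a neopentyl-type enolate to a di-ortho-substituted arene. It is not expected to control C6, so 22 is sorted into the useful epimer 24 with recycling of the other, and the phenol is then unmasked.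

19 ⇐ 15 (through 17 and 18). The two C13–O bonds are removed. The C13 oxygen is introduced while C13 is the only enolisable position of the enone, so the ring C carbonyl never has to be moved later. The ketal also removes the only ketone α-hydrogens before the enolate coupling.

15 ⇐ 12 + 13 (through 14). The C6–C8 bond and the C12=O bond are cut. A sigmatropic shift makes the quaternary C8 from a secondary carbinol, which is easy to obtain as one enantiomer. The forward oxidation must pick the single allylic methylene.

12 ⇐ 7 + 8 (through 11). The C8–C15 bond is cut, which leads to a vinylogous ester and a silylated propargyl halide. The carbinol centre of 12 is the only source of absolute configuration, so the reduction of 11 must be enantioselective.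

6 ⇐ 1 (through 2, 3, 4). The C4–C19 bond and two O-protecting groups are removed. The carboxyl is placed last, between bromine and oxygen, where ortho-metalation is unambiguous.

## Other disconnections considered

Alternative 1: The cut removes C8–C14 and C13–C16, so rings C and D are formed on a finished ring A/B diester. In the forward step a methyl ketone enolate (C14) adds to C8 of a C6=C8 enoate, and a C16 ester enolate then adds to the C13 ketone in the same flask, giving A1.
- In its favour: two rings, two C–C bonds and the C8 and C13 centres come from one operation. The oxygen arrives on C13 as the tertiary alcohol, and C20 is at the acid level throughout. On both points A1 is better than the chosen plan, which spends steps 9–11 on the C13 oxygen and steps 22–23 on C20.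
- Against it here: C8 is a fully substituted β-carbon, so the conjugate addition that makes it quaternary should be slow and reversible. Its face must be set by remote centres. C17 is a carboxyl that still has to become the exocyclic methylene. The whole C4/C5/C10 array must be built first by other chemistry.
- Comparison: on structure the chosen plan joins two flat rings early, while this plan closes the bridged system late on an elaborate bicycle. On mechanism both rest on a reversible Michael addition; this one loses no aromaticity, which makes it equal or slightly better on driving force. On step economy the savings at C13 and C20 are offset by the C17 adjustment and a longer ring A/B synthesis, so the two are judged about equal.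

Alternative 2: The cut removes C1–C10 and C3–C4, that is ring A. In the forward step a ring B β-keto ester is added through C10 to an acrylate ester under Cs2CO3, and a lithium amide then drives a Dieckmann closure between C4 and C3, giving A2.
- In its favour: the reagents are cheap and the reaction types very reliable, with no dearomatisation and no rearomatisation risk. C20 is an ester from the start, which is better than the chosen plan. A2 has the same C3 ketone/C4 ester pair as 27, so C4 methylation and C3 removal would be equal in both plans. The trans A/B fusion is already present, which is better than having to set C5 by reduction.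
- Against it here: A2 holds only rings A and B. C8 is a methylene and C9 a ketone, so the quaternary C8, ring C, ring D and the C13 carbinol, the harder half of the molecule, all remain.
- Comparison: on structure this annulation solves the easier ring, whereas the chosen key step fixes C8, C9 and C10 together. On mechanism it is the safer two-electron chemistry. On step economy it is short up to A2 and long after it, so overall it is judged longer.

Alternative 3: The cut is a ring contraction at C5–C6. A six-membered ring B carrying a diazo carbonyl function, in a natural ent-kaurane relay, is photolysed in an alcohol; C5 migrates in a Wolff rearrangement and the former carbonyl carbon becomes the C7 ester, giving A3.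
- In its favour: rings A, C and D, the 13-hydroxy-16-ene unit and every stereocentre except C6 come from the relay. The step count to the ring system and the stereochemical security are better than in the chosen plan. C6 would need base equilibration, which is equal to the chosen plan.
- Against it here: A3 carries C20 as an unactivated angular methyl, and taking it to a carboxyl needs a multi-step remote functionalisation that the chosen plan avoids. The route is a relay from a complex natural product and not a construction from simple materials. The exocyclic alkene must survive diazo transfer and photolysis.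
- Comparison: on structure the relay is superior for everything except C20. On mechanism the contraction is well precedented. On step economy it is best up to A3 and then loses the advantage at C20, the carbon that distinguishes the target.

Key step: step 15

Remarks on the chemistry (assumptions and corrections):
- Gibberellane numbering (C1–C20) is used in the text for all intermediates.
- Correction: the constitution and the C8, C9 and C10 configurations of the ring B precursor and of the dienone are those the target requires. A precursor with the target's configuration at C6 is, however, the mismatched epimer for this closure (reasoning in step 15). The route uses the other C6 epimer (25), obtains the dienone with C7 cis to C20 (26), and inverts C6 in step 20.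
- Design changes to the precursor: the alkyne is carried as C–SiMe3 and the phenol as a MOM ether until after the Pd coupling, C13 is carried as a dioxolane, and the C20 ether is 4-methoxybenzyl (PMB).
- Assumption: once ring A is saturated, the C6 epimer with C7 trans to C4 (the natural one) is the more stable, so NaOMe equilibration delivers it.

## Steps

Step 1
Reactants: 1 2-bromo-4-hydroxybenzaldehyde
Product: 2 2-bromo-4-(methoxymethoxy)benzaldehyde
Conditions: MOMCl, i-Pr2NEt, CH2Cl2, 0 °C to rt
Reagents that add atoms: chloromethyl methyl ether, COCCl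
Why: O-alkylation of the phenol (Williamson type); the MOM acetal later directs ortho-lithiation and is removable with mild acid.

Step 2
Reactants: 2 2-bromo-4-(methoxymethoxy)benzaldehyde
Product: 3 [2-bromo-4-(methoxymethoxy)phenyl]methanol
Conditions: NaBH4, MeOH, 0 °C
Reagents that add atoms: none
Why: Borohydride reduction of the aldehyde; aryl bromide and acetal are inert.

Step 3
Reactants: 3 [2-bromo-4-(methoxymethoxy)phenyl]methanol
Product: 4 2-bromo-1-{[(4-methoxyphenyl)methoxy]methyl}-4-(methoxymethoxy)benzene
Conditions: NaH, PMBCl, Bu4NI (cat.), DMF, 0 °C to rt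
Reagents that add atoms: 4-methoxybenzyl chloride, COc1ccc(CCl)cc1
Why: Williamson etherification; the PMB group is chosen because its oxidative removal later tolerates the exocyclic alkene, which hydrogenolysis of a benzyl ether would not.

Step 4
Reactants: 4 2-bromo-1-{[(4-methoxyphenyl)methoxy]methyl}-4-(methoxymethoxy)benzene
Product: 6 methyl 2-bromo-3-{[(4-methoxyphenyl)methoxy]methyl}-6-(methoxymethoxy)benzoate, via aryllithium 5 (not isolated)
Conditions: LiN(i-Pr)2, THF, −78 °C; then ClCO2Me (inverse addition), −78 °C
Reagents that add atoms: methyl chloroformate, COC(=O)Cl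
Why: Directed ortho-metalation: the C–H flanked by bromine and the MOM ether is the most acidic site, as in 3-bromoanisole-type arenes; at −78 °C the ortho-bromo aryllithium should not lose LiBr, and acylation gives the future C19 ester.

Step 5
Reactants: 7 3-bromo-1-(trimethylsilyl)prop-1-yne; 8 3-ethoxycyclohex-2-en-1-one
Product: 11 3-[3-(trimethylsilyl)prop-2-yn-1-yl]cyclohex-2-en-1-one, via Grignard reagent 9 (not isolated), via carbinol 10 (not isolated)
Conditions: Mg (I2-activated), Et2O, 0 °C; then 8, −20 °C to rt; then 1 M HCl, 0 °C
Reagents that add atoms: none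
Why: Stork–Danheiser sequence: 1,2-addition of the silylated propargyl/allenyl magnesium reagent to the vinylogous ester (the silyl group steers it to the propargyl product), then cold acid hydrolysis and dehydration to the transposed enone.

Step 6
Reactants: 11 3-[3-(trimethylsilyl)prop-2-yn-1-yl]cyclohex-2-en-1-one
Product: 12 (1R)-3-[3-(trimethylsilyl)prop-2-yn-1-yl]cyclohex-2-en-1-ol
Conditions: (S)-2-methyl-CBS-oxazaborolidine (10 mol%), catecholborane, toluene, −78 °C
Reagents that add atoms: none
Why: Corey–Bakshi–Shibata reduction; the alkene side of the enone acts as the large group, so the (S)-catalyst should give the (R)-carbinol, the only source of absolute configuration in the route.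

Step 7
Reactants: 12 (1R)-3-[3-(trimethylsilyl)prop-2-yn-1-yl]cyclohex-2-en-1-ol; 13 trimethyl orthoacetate
Product: 14 methyl 2-[(1S)-1-[3-(trimethylsilyl)prop-2-yn-1-yl]cyclohex-2-en-1-yl]acetate
Conditions: EtCO2H (cat.), xylene, 140 °C, MeOH distilled off
Reagents that add atoms: none
Why: Johnson–Claisen rearrangement; the suprafacial [3,3] shift places C6 on the face that carried the C–O bond, so the carbinol configuration becomes that of quaternary C8, and the C9=C11 alkene and the C6–C7 ester arm appear together.

Step 8
Reactants: 14 methyl 2-[(1S)-1-[3-(trimethylsilyl)prop-2-yn-1-yl]cyclohex-2-en-1-yl]acetate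
Product: 15 methyl 2-[(1S)-4-oxo-1-[3-(trimethylsilyl)prop-2-yn-1-yl]cyclohex-2-en-1-yl]acetate
Conditions: Rh2(cap)4 (cap = caprolactamate, 1 mol%), t-BuOOH, K2CO3, CH2Cl2, rt
Reagents that add atoms: tert-butyl hydroperoxide, CC(C)(C)OO
Why: Allylic C–H oxidation; C12 is the only allylic methylene (the other allylic position is quaternary C8), so the enone is regiodefined, and the hindered propargylic methylene should react more slowly.

Step 9
Reactants: 15 methyl 2-[(1S)-4-oxo-1-[3-(trimethylsilyl)prop-2-yn-1-yl]cyclohex-2-en-1-yl]acetate
Product: 17 methyl 2-[(1R)-5-hydroxy-4-oxo-1-[3-(trimethylsilyl)prop-2-yn-1-yl]cyclohex-2-en-1-yl]acetate (both C13 epimers), via lithium dienolate 16 (not isolated)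
Conditions: LiN(i-Pr)2, THF, −78 °C; then 2-(phenylsulfonyl)-3-phenyloxaziridine, −78 °C
Reagents that add atoms: 2-(phenylsulfonyl)-3-phenyloxaziridine, O=S(=O)(c1ccccc1)N1OC1c1ccccc1
Why: Kinetic α′-enolisation of the enone (more acidic than the ester; the γ-position is quaternary C8) and oxaziridine hydroxylation put the oxygen on C13, the only place it can go.

Step 10
Reactants: 17 methyl 2-[(1R)-5-hydroxy-4-oxo-1-[3-(trimethylsilyl)prop-2-yn-1-yl]cyclohex-2-en-1-yl]acetate
Product: 18 methyl 2-[(1R)-3-hydroxy-4-oxo-1-[3-(trimethylsilyl)prop-2-yn-1-yl]cyclohexa-2,5-dien-1-yl]acetate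
Conditions: DMP (1,1,1-triacetoxy-1,2-benziodoxol-3-one), NaHCO3, CH2Cl2, rt
Reagents that add atoms: none
Why: Oxidation of the acyloin to the 1,2-dione, which should rest as its enol (diosphenol); both C13 epimers converge.

Step 11
Reactants: 18 methyl 2-[(1R)-3-hydroxy-4-oxo-1-[3-(trimethylsilyl)prop-2-yn-1-yl]cyclohexa-2,5-dien-1-yl]acetate
Product: 19 methyl 2-[(7R)-10-oxo-7-[3-(trimethylsilyl)prop-2-yn-1-yl]-1,4-dioxaspiro[4.5]dec-8-en-7-yl]acetate
Conditions: ethylene glycol, TsOH (cat.), benzene, reflux (Dean–Stark)
Reagents that add atoms: ethane-1,2-diol, OCCO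
Why: Acid-catalysed mono-ketalisation at the non-conjugated C13 carbonyl, as with cyclohexane-1,2-dione; the conjugated C12 carbonyl is less electrophilic. The dioxolane stores the C13 oxygen and removes the last ketone α-hydrogens.

Step 12
Reactants: 19 methyl 2-[(7R)-10-oxo-7-[3-(trimethylsilyl)prop-2-yn-1-yl]-1,4-dioxaspiro[4.5]dec-8-en-7-yl]acetate; 6 methyl 2-bromo-3-{[(4-methoxyphenyl)methoxy]methyl}-6-(methoxymethoxy)benzoate
Product: 22 methyl 2-[2-methoxy-2-oxo-1-[(7S)-10-oxo-7-[3-(trimethylsilyl)prop-2-yn-1-yl]-1,4-dioxaspiro[4.5]dec-8-en-7-yl]ethyl]-3-{[(4-methoxyphenyl)methoxy]methyl}-6-(methoxymethoxy)benzoate (both C6 epimers), via lithium enolate 20 (not isolated), via zinc enolate 21 (not isolated)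
Conditions: LiN(SiMe3)2, THF, −78 °C; ZnCl2, −78 °C to rt; then 6, Pd(dba)2 (dba = dibenzylideneacetone, 5 mol%), P(t-Bu)3 (10 mol%), THF, 60 °C
Reagents that add atoms: none
Why: Pd-catalysed α-arylation of an ester through its zinc enolate forms C5–C6; the ester α-carbon is the only acidic C–H (C13 ketalised, alkyne silylated, phenol masked) and the zinc enolate spares the enone. Remote C8 is not expected to control the new C6 centre, so 22 is taken on as the mixture of both C6 epimers.

Step 13
Reactants: 22 methyl 2-[2-methoxy-2-oxo-1-[(7S)-10-oxo-7-[3-(trimethylsilyl)prop-2-yn-1-yl]-1,4-dioxaspiro[4.5]dec-8-en-7-yl]ethyl]-3-{[(4-methoxyphenyl)methoxy]methyl}-6-(methoxymethoxy)benzoate (both C6 epimers)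
Product: 24 methyl 2-[(1S)-2-methoxy-2-oxo-1-[(7S)-10-oxo-7-[3-(trimethylsilyl)prop-2-yn-1-yl]-1,4-dioxaspiro[4.5]dec-8-en-7-yl]ethyl]-3-{[(4-methoxyphenyl)methoxy]methyl}-6-(methoxymethoxy)benzoate (single 6S epimer), via potassium enolate 23 (not isolated)
Conditions: SiO2 chromatography (24 collected); 6R fraction: KN(SiMe3)2, THF, −78 °C, then AcOH, −78 °C; chromatography again (two cycles)
Reagents that add atoms: none
Why: Separation of diastereomers with base recycling: the α-aryl ester C–H is by far the most acidic C–H of 22, so KN(SiMe3)2 turns the unwanted 6R fraction into the planar enolate 23, and kinetic protonation returns a mixture of epimers from which more 24 is taken. Only 24 has the C6 configuration that step 15 needs.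

Step 14
Reactants: 24 methyl 2-[(1S)-2-methoxy-2-oxo-1-[(7S)-10-oxo-7-[3-(trimethylsilyl)prop-2-yn-1-yl]-1,4-dioxaspiro[4.5]dec-8-en-7-yl]ethyl]-3-{[(4-methoxyphenyl)methoxy]methyl}-6-(methoxymethoxy)benzoate
Product: 25 methyl 6-hydroxy-2-[(1S)-2-methoxy-2-oxo-1-[(7S)-10-oxo-7-[3-(trimethylsilyl)prop-2-yn-1-yl]-1,4-dioxaspiro[4.5]dec-8-en-7-yl]ethyl]-3-{[(4-methoxyphenyl)methoxy]methyl}benzoate
Conditions: HCl (0.5 M) in MeOH, 0 °C to rt
Reagents that add atoms: none
Why: Acid cleavage of the aryl MOM acetal, helped by the ortho ester; the dioxolane next to the C12 carbonyl should hydrolyse far more slowly (destabilised oxocarbenium ion), the PMB ether and silylalkyne should survive dilute HCl, and acid does not epimerise C6.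

Step 15
Reactants: 25 methyl 6-hydroxy-2-[(1S)-2-methoxy-2-oxo-1-[(7S)-10-oxo-7-[3-(trimethylsilyl)prop-2-yn-1-yl]-1,4-dioxaspiro[4.5]dec-8-en-7-yl]ethyl]-3-{[(4-methoxyphenyl)methoxy]methyl}benzoate
Product: 26 tetracyclic dienone: ring A 1,4-dien-3-one with C4 CO2Me, ring C 12-ketone and 13,13-ethylenedioxy, C6 CO2Me, C10 CH2O-PMB, C8 3-(trimethylsilyl)prop-2-ynyl; C8, C9, C10 as in the target, C7 cis to C20
Conditions: Cs2CO3 (0.3 equiv), MeCN, 0 °C to rt; AcOH quench at 0 °C
Reagents that add atoms: none
Why: Intramolecular dearomative Michael addition of a para-substituted phenolate, the base-mediated phenol-to-enone dearomatisation being the closest known reaction type: the phenolate of 25 acts as a vinylogous enolate, its para carbon C10 adds to the enone β-carbon C9, and the ring C enolate is protonated by unreacted phenol, so that Cs2CO3 is needed only in catalytic amount. Ring B closes in the 5-exo-trig mode and ring A emerges as a cross-conjugated dienone whose C4 ester makes it a vinylogous β-keto ester. C9 can be reached only on the face of C8 that carries C6, which fixes the cis B/C fusion. C10 is controlled by C6 through allylic 1,3-strain: in the closing conformer H6 must lie near the arene plane beside the C19 ester, so C8 and C7 sit on opposite faces of ring A, C9 bonds to C10 anti to C7 and C20 is pushed syn to C7; with the 6S epimer this places C20 on the side of C11 and C14, as the target requires. The step needs para-carbon attack over oxygen attack and one arene face: oxygen attack would be a reversible seven-membered closure, the ortho carbon C4 is blocked by its ester and C2 cannot reach C9, and catalytic Cs2CO3 at or below room temperature should not epimerise the weakly acidic C6–H of 25. The cold AcOH quench protonates all anionic species at once and so limits retro-Michael rearomatisation. The C7-cis-C20 arrangement of 26 is used in step 16 and corrected in step 20.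

Step 16
Reactants: 26 tetracyclic dienone (as above)
Product: 27 ring A β-keto ester: as 26 with C1–C2 and C4–C5 saturated (3-oxo, C4–H CO2Me, enolisable), H5 trans to C20, C7 cis to C20
Conditions: [(Ph3P)CuH]6 (0.6 equiv), H2O (2 equiv), benzene, rt
Reagents that add atoms: none
Why: Conjugate reduction with [(Ph3P)CuH]6 saturates C1=C2 and the doubly activated C4=C5 and leaves the isolated C12 ketone, the esters and the silylalkyne alone; hydride should reach C5 from the face opposite C20 and C7, which both lie on the other face, so H5 ends trans to C20 (trans A/B fusion).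

Step 17
Reactants: 27 ring A β-keto ester (as above)
Product: 28 C4-methylated 3,12-diketone: as 27 with C18 methyl on C4 trans to C20 (C19 ester cis to C20)
Conditions: K2CO3, MeI, acetone, 40 °C
Reagents that add atoms: iodomethane, CI
Why: C-alkylation of the β-keto ester enolate; MeI should approach anti to the axial C20 group, the established sense for 3-oxo-4-carboalkoxy rings with an angular substituent, which leaves the C19 ester axial and cis to C20.

Step 18
Reactants: 28 C4-methylated 3,12-diketone (as above)
Product: 29 3,12-bis(4-methylbenzenesulfonylhydrazone) of 28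
Conditions: TsNHNH2 (3 equiv), AcOH (cat.), EtOH, 70 °C
Reagents that add atoms: 4-methylbenzenesulfonohydrazide, Cc1ccc(cc1)S(=O)(=O)NN
Why: Condensation at both ketones; 3-ketones flanked by a quaternary C4 form tosylhydrazones, as 4,4-disubstituted 3-oxo terpenoids do, and the sulfonamide N–H is too weak a nucleophile to attack the C19 ester.

Step 19
Reactants: 29 3,12-bis(4-methylbenzenesulfonylhydrazone) of 28
Product: 30 3,12-dideoxy compound: ring A and C11–C12 saturated, C13 dioxolane, C7 and C19 methyl esters, C20 CH2O-PMB, silylalkyne, C7 still cis to C20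
Conditions: catecholborane, CHCl3, 0 °C to rt; then NaOAc·3H2O, reflux
Reagents that add atoms: none
Why: Hydride reduction of the tosylhydrazones and loss of sulfinate and N2 turn both C=N carbons into methylenes under conditions too mild for retro-Claisen cleavage at C3–C4; the C3 and C12 oxygens, which have done their work, leave in one operation.

Step 20
Reactants: 30 3,12-dideoxy compound (as above)
Product: 32 C13 ketone: terminal alkyne on C8, C7 and C19 methyl esters, C20 CH2O-PMB, natural C6 (C7 trans to C20), via alkyne ketal 31 (not isolated)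
Conditions: NaOMe, MeOH, 65 °C; then 2 M HCl, THF, rt
Reagents that add atoms: water, O
Why: NaOMe cleaves the alkynyl–silicon bond and equilibrates C6 through the ester enolate to the epimer with C7 trans to C4, the natural one; aqueous acid then hydrolyses the dioxolane, which is no longer next to a carbonyl, to the C13 ketone.

Step 21
Reactants: 32 C13 ketone (as above)
Product: 33 13-hydroxy-16-ene tetracycle: 7,19-dimethyl ester with C20 CH2O-PMB
Conditions: SmI2 (4 equiv), HMPA, t-BuOH, THF, 0 °C to rt
Reagents that add atoms: none
Why: Ketyl–alkyne reductive cyclisation (5-exo-dig), a reaction type long used for bicyclo[3.2.1]octane carbinols of this kind: the C13 ketyl adds to C16 and the vinyl radical is reduced and protonated to the exocyclic methylene; the one-carbon bridge allows only one configuration at C13.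

Step 22
Reactants: 33 13-hydroxy-16-ene tetracycle with C20 CH2O-PMB (as above)
Product: 34 C20 primary alcohol (13,20-diol 7,19-dimethyl ester)
Conditions: DDQ, CH2Cl2/pH 7 phosphate buffer, 0 °C; crude product used at once
Reagents that add atoms: none
Why: Oxidative PMB cleavage under neutral conditions spares the acid-sensitive 13-hydroxy-16-ene unit; the cold, buffered work-up and immediate use are chosen so that the C20 alcohol does not lactonise onto the C19 ester.

Step 23
Reactants: 34 C20 primary alcohol (as above)
Product: 36 7,19-dimethyl ester of the target (free C20 acid), via aldehyde 35 (not isolated)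
Conditions: DMP, NaHCO3, CH2Cl2, 0 °C; then NaClO2, NaH2PO4, 2-methyl-2-butene, t-BuOH/H2O, rt
Reagents that add atoms: sodium chlorite, [Na+].[O-]Cl=O
Why: The periodinane oxidises the neopentyl primary alcohol and cannot touch the tertiary 13-hydroxyl; Pinnick oxidation then gives the acid, with the scavenger protecting the exocyclic alkene from hypochlorite.

Step 24
Reactants: 36 7,19-dimethyl ester of the target (free C20 acid)
Product: 37 the target gibberellin (13-hydroxy-16-ene C20-gibberellin 7,19,20-trioic acid)
Conditions: LiSPr (preformed), HMPA, rt; then 1 M HCl to pH 3, 0 °C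
Reagents that add atoms: none
Why: SN2 demethylation by LiSPr at the O–CH3 carbons cleaves the hindered C19 ester and the C7 ester without attack at carbonyl carbon; the thiolate is too weak a base to epimerise C6 and the C/D unit is stable to it.

## Compound list

1 | 2-bromo-4-hydroxybenzaldehyde | O=Cc1ccc(O)cc1Br | starting material
2 | 2-bromo-4-(methoxymethoxy)benzaldehyde | COCOc1ccc(C=O)c(Br)c1 | intermediate
3 | [2-bromo-4-(methoxymethoxy)phenyl]methanol | COCOc1ccc(CO)c(Br)c1 | intermediate
4 | 2-bromo-1-{[(4-methoxyphenyl)methoxy]methyl}-4-(methoxymethoxy)benzene | COCOc1ccc(COCc2ccc(OC)cc2)c(Br)c1 | intermediate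
5 | {2-bromo-3-{[(4-methoxyphenyl)methoxy]methyl}-6-(methoxymethoxy)phenyl}lithium | COCOc1ccc(COCc2ccc(OC)cc2)c(Br)c1[Li] | intermediate
6 | methyl 2-bromo-3-{[(4-methoxyphenyl)methoxy]methyl}-6-(methoxymethoxy)benzoate | COCOc1ccc(COCc2ccc(OC)cc2)c(Br)c1C(=O)OC | intermediate
7 | 3-bromo-1-(trimethylsilyl)prop-1-yne | C[Si](C)(C)C#CCBr | starting material
8 | 3-ethoxycyclohex-2-en-1-one | CCOC1=CC(=O)CCC1 | starting material
9 | [3-(trimethylsilyl)prop-2-yn-1-yl]magnesium bromide (propargyl/allenyl reagent) | C[Si](C)(C)C#CC[Mg]Br | intermediate
10 | 3-ethoxy-1-[3-(trimethylsilyl)prop-2-yn-1-yl]cyclohex-2-en-1-ol (racemic) | CCOC1=CC(O)(CC#C[Si](C)(C)C)CCC1 | intermediate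
11 | 3-[3-(trimethylsilyl)prop-2-yn-1-yl]cyclohex-2-en-1-one | C[Si](C)(C)C#CCC1=CC(=O)CCC1 | intermediate
12 | (1R)-3-[3-(trimethylsilyl)prop-2-yn-1-yl]cyclohex-2-en-1-ol | O[C@H]1C=C(CC#C[Si](C)(C)C)CCC1 | intermediate
13 | trimethyl orthoacetate (1,1,1-trimethoxyethane) | CC(OC)(OC)OC | starting material
14 | methyl 2-[(1S)-1-[3-(trimethylsilyl)prop-2-yn-1-yl]cyclohex-2-en-1-yl]acetate | C[Si](C)(C)C#CC[C@]1(C=CCCC1)CC(=O)OC | intermediate
15 | methyl 2-[(1S)-4-oxo-1-[3-(trimethylsilyl)prop-2-yn-1-yl]cyclohex-2-en-1-yl]acetate | C[Si](C)(C)C#CC[C@]1(C=CC(=O)CC1)CC(=O)OC | intermediate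
16 | lithium dienolate of 15 (O–Li on C12, C12=C13) | C[Si](C)(C)C#CC[C@]1(C=CC(O[Li])=CC1)CC(=O)OC | intermediate
17 | methyl 2-[(1R)-5-hydroxy-4-oxo-1-[3-(trimethylsilyl)prop-2-yn-1-yl]cyclohex-2-en-1-yl]acetate (both epimers at the carbinol carbon) | C[Si](C)(C)C#CC[C@]1(C=CC(=O)C(O)C1)CC(=O)OC | intermediate
18 | methyl 2-[(1R)-3-hydroxy-4-oxo-1-[3-(trimethylsilyl)prop-2-yn-1-yl]cyclohexa-2,5-dien-1-yl]acetate | C[Si](C)(C)C#CC[C@]1(C=CC(=O)C(O)=C1)CC(=O)OC | intermediate
19 | methyl 2-[(7R)-10-oxo-7-[3-(trimethylsilyl)prop-2-yn-1-yl]-1,4-dioxaspiro[4.5]dec-8-en-7-yl]acetate | C[Si](C)(C)C#CC[C@]1(C=CC(=O)C2(OCCO2)C1)CC(=O)OC | intermediate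
20 | lithium ester enolate of 19 | C[Si](C)(C)C#CC[C@]1(C=CC(=O)C2(OCCO2)C1)C=C(OC)O[Li] | intermediate
21 | chlorozinc ester enolate of 19 | C[Si](C)(C)C#CC[C@]1(C=CC(=O)C2(OCCO2)C1)C=C(OC)O[Zn]Cl | intermediate
22 | methyl 2-[2-methoxy-2-oxo-1-[(7S)-10-oxo-7-[3-(trimethylsilyl)prop-2-yn-1-yl]-1,4-dioxaspiro[4.5]dec-8-en-7-yl]ethyl]-3-{[(4-methoxyphenyl)methoxy]methyl}-6-(methoxymethoxy)benzoate (both C6 epimers) | C[Si](C)(C)C#CC[C@]1(C=CC(=O)C2(OCCO2)C1)C(C(=O)OC)c1c(C(=O)OC)c(OCOC)ccc1COCc1ccc(OC)cc1 | intermediate
23 | potassium ester enolate of 22 (C6 planar) | C[Si](C)(C)C#CC[C@]1(C=CC(=O)C2(OCCO2)C1)C(=C(OC)O[K])c1c(C(=O)OC)c(OCOC)ccc1COCc1ccc(OC)cc1 | intermediate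
24 | methyl 2-[(1S)-2-methoxy-2-oxo-1-[(7S)-10-oxo-7-[3-(trimethylsilyl)prop-2-yn-1-yl]-1,4-dioxaspiro[4.5]dec-8-en-7-yl]ethyl]-3-{[(4-methoxyphenyl)methoxy]methyl}-6-(methoxymethoxy)benzoate (single 6S epimer) | C[Si](C)(C)C#CC[C@]1(C=CC(=O)C2(OCCO2)C1)[C@H](C(=O)OC)c1c(C(=O)OC)c(OCOC)ccc1COCc1ccc(OC)cc1 | intermediate
25 | methyl 6-hydroxy-2-[(1S)-2-methoxy-2-oxo-1-[(7S)-10-oxo-7-[3-(trimethylsilyl)prop-2-yn-1-yl]-1,4-dioxaspiro[4.5]dec-8-en-7-yl]ethyl]-3-{[(4-methoxyphenyl)methoxy]methyl}benzoate | C[Si](C)(C)C#CC[C@]1(C=CC(=O)C2(OCCO2)C1)[C@H](C(=O)OC)c1c(C(=O)OC)c(O)ccc1COCc1ccc(OC)cc1 | intermediate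
26 | tetracyclic dienone (1,4-dien-3-one, 12-oxo, 13,13-ethylenedioxy, C7 and C19 methyl esters, C20 CH2O-PMB, silylpropynyl on C8; C7 cis to C20) | C[Si](C)(C)C#CC[C@]23CC4(OCCO4)C(=O)C[C@H]2[C@]1(COCc4ccc(OC)cc4)C=CC(=O)C(C(=O)OC)=C1[C@H]3C(=O)OC | intermediate
27 | ring A β-keto ester (3-oxo, C4–H, H5 trans to C20; otherwise as 26) | C[Si](C)(C)C#CC[C@]23CC4(OCCO4)C(=O)C[C@H]2[C@]1(COCc4ccc(OC)cc4)CCC(=O)C(C(=O)OC)[C@H]1[C@H]3C(=O)OC | intermediate
28 | C4-methylated 3,12-diketone (C18 trans to C20) | C[Si](C)(C)C#CC[C@]23CC4(OCCO4)C(=O)C[C@H]2[C@]1(COCc4ccc(OC)cc4)CCC(=O)[C@@](C)(C(=O)OC)[C@H]1[C@H]3C(=O)OC | intermediate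
29 | 3,12-bis(4-methylbenzenesulfonylhydrazone) of 28 | C[Si](C)(C)C#CC[C@]23CC4(OCCO4)C(=NNS(=O)(=O)c4ccc(C)cc4)C[C@H]2[C@]1(COCc4ccc(OC)cc4)CCC(=NNS(=O)(=O)c4ccc(C)cc4)[C@@](C)(C(=O)OC)[C@H]1[C@H]3C(=O)OC | intermediate
30 | 3,12-dideoxy compound (C13 dioxolane, silylalkyne, C7 cis to C20) | C[Si](C)(C)C#CC[C@]23CC4(OCCO4)CC[C@H]2[C@]1(COCc4ccc(OC)cc4)CCC[C@@](C)(C(=O)OC)[C@H]1[C@H]3C(=O)OC | intermediate
31 | terminal alkyne ketal with natural C6 (C7 trans to C20) | C#CC[C@]23CC4(OCCO4)CC[C@H]2[C@]1(COCc4ccc(OC)cc4)CCC[C@@](C)(C(=O)OC)[C@H]1[C@@H]3C(=O)OC | intermediate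
32 | C13 ketone with prop-2-ynyl on C8 (7,19-dimethyl ester, C20 CH2O-PMB) | C#CC[C@]23CC(=O)CC[C@H]2[C@]1(COCc4ccc(OC)cc4)CCC[C@@](C)(C(=O)OC)[C@H]1[C@@H]3C(=O)OC | intermediate
33 | 13-hydroxy-16-ene tetracycle, 7,19-dimethyl ester, C20 CH2O-PMB | C=C1C[C@]23C[C@@]1(O)CC[C@H]2[C@]1(COCc4ccc(OC)cc4)CCC[C@@](C)(C(=O)OC)[C@H]1[C@@H]3C(=O)OC | intermediate
34 | 13,20-diol 7,19-dimethyl ester (C20 CH2OH) | C=C1C[C@]23C[C@@]1(O)CC[C@H]2[C@]1(CO)CCC[C@@](C)(C(=O)OC)[C@H]1[C@@H]3C(=O)OC | intermediate
35 | C20 aldehyde (13-hydroxy-20-oxo 7,19-dimethyl ester) | C=C1C[C@]23C[C@@]1(O)CC[C@H]2[C@]1(C=O)CCC[C@@](C)(C(=O)OC)[C@H]1[C@@H]3C(=O)OC | intermediate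
36 | 7,19-dimethyl ester of the target (free C20 acid) | C=C1C[C@]23C[C@@]1(O)CC[C@H]2[C@]1(C(=O)O)CCC[C@@](C)(C(=O)OC)[C@H]1[C@@H]3C(=O)OC | intermediate
37 | the target gibberellin (13-hydroxy-16-ene C20-gibberellin 7,19,20-trioic acid; number 17 of the A series) | C=C1C[C@]23C[C@@]1(O)CC[C@H]2[C@]1(C(=O)O)CCC[C@@](C)(C(=O)O)[C@H]1[C@@H]3C(=O)O | target

## Step count and least certain steps

Total: 24 steps. Longest linear sequence: 20 steps (steps 5–24, from 7 and 8 to 37). The arene branch (steps 1–4) joins at step 12.

Step 15 (key step). The closure makes a bond between a tertiary and a quaternary carbon, and in the required transition state C11 lies close to C20. If it is slow, retro-Michael rearomatisation and base-induced scrambling of C6 in 25 would compete; with C6 scrambled the relay to C10 is lost and facial selectivity at C10 falls. Fallback: a silyl-transfer (Mukaiyama–Michael type, Lewis-base-catalysed) closure. It sets out from 25, which is silylated at the phenol (Me3SiCl, Et3N, CH2Cl2) to the aryl trimethylsilyl ether F1. A catalytic amount of Bu4N+ Ph3SiF2− in THF at −20 °C releases a little phenoxide, which cyclises as before. The C12 enolate is now captured by silyl transfer from F1 to give the enol silane F2, which cannot revert and which frees phenoxide for the next turnover. Buffered hydrolysis (pH 5) of F2 returns to the route at 26.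

Step 12. Reductive elimination has to join an enolate carbon next to quaternary C8 to an aryl group with two ortho substituents; the coupling may stall and hydrodebromination of the arene may take over. Fallback: the polarity is reversed. From 19, LiN(SiMe3)2 and Me3SiCl give the silyl ketene acetal F3, which N-bromosuccinimide converts into the α-bromo ester F4. Separately, zinc dust with LiCl in THF at 50 °C inserts into the C–Br bond of 6, which is activated by the ortho ester, to give the arylzinc bromide F5. A nickel-catalysed Negishi coupling (NiCl2·glyme, 4,4′-di-tert-butyl-2,2′-bipyridine), in which a C6 radical is captured at nickel and which is therefore less sensitive to crowding, returns to the route at 22.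

Step 16. The C6–H of 26 is acidic; if C6 scrambles before or during the reduction, C7 moves to the face opposite C20, both faces of C5 are then shielded, and facial selectivity at C5 erodes. Fallback: C6 is made planar when the C5 hydrogen is installed. From 26, K2CO3/MeI alkylates the extended enolate at C4, the terminus flanked by two carbonyl groups (deconjugative methylation, anti to C20), to give the Δ5(6)-ene diester F6. [(Ph3P)CuH]6 then saturates C1=C2 to give the 1,2-dihydro compound F7. Hydrogen-atom-transfer reduction of the hindered enoate (Mn(dpm)3 with dpm = dipivaloylmethanate, PhSiH3, t-BuOOH, i-PrOH) should deliver hydrogen to C5 and to C6 from the face opposite the axial C19 and C20 groups, which returns to the route at 28.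

Step 18. The C3 ketone lies between quaternary C4 and the ring; condensation, or the later hydride transfer to this hydrazone in step 19, may be incomplete and stop at deoxygenation of C12 alone. Fallback: radical deoxygenation of the alcohols (Barton–McCombie). From 28, NaBH4 in MeOH reduces both ketones to the 3,12-diol F8; phenyl chlorothionoformate with DMAP gives the bis(thionocarbonate) F9; Bu3SnH (kept concentrated, so that cyclisation of the carbon radicals onto the alkyne cannot compete) with AIBN in toluene at 100 °C removes both oxygens and returns to the route at 30. The silylated internal alkyne should resist hydrostannylation.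

Step 22. Once the C20 alcohol is free it lies 1,3-diaxial to the C19 ester, and transesterification to the six-membered lactone may outrun the oxidation of step 23. Fallback: the lactone is accepted and C20 is oxidised in base, where the ring cannot close. From 34, TsOH (cat.) in CH2Cl2 completes the closure to the 19,20-lactone F10. KOH in aqueous MeOH at reflux opens the lactone and saponifies the C7 ester to the dipotassium hydroxy dicarboxylate F11. Oxidation in the same basic medium with RuCl3 (cat.) and K2S2O8 in 1 M KOH, conditions that oxidise primary alcohols to carboxylates and should spare the isolated alkene, followed by acidification to pH 3 at 0 °C, returns to the route at 37 and makes step 24 unnecessary.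

## Further compounds

F1 | step 15 | trimethylsilyl ether of 25 (silylated at the phenol oxygen) | C[Si](C)(C)C#CC[C@]1(C=CC(=O)C2(OCCO2)C1)[C@H](C(=O)OC)c1c(C(=O)OC)c(O[Si](C)(C)C)ccc1COCc1ccc(OC)cc1
F2 | step 15 | C12 trimethylsilyl enol ether of 26 (C11=C12) | C[Si](C)(C)C#CC[C@]23CC4(OCCO4)C(O[Si](C)(C)C)=C[C@H]2[C@]1(COCc4ccc(OC)cc4)C=CC(=O)C(C(=O)OC)=C1[C@H]3C(=O)OC
F3 | step 12 | trimethylsilyl ketene acetal of 19 | C[Si](C)(C)C#CC[C@]1(C=CC(=O)C2(OCCO2)C1)C=C(OC)O[Si](C)(C)C
F4 | step 12 | α-bromo ester from 19 (bromine on C6, both epimers) | C[Si](C)(C)C#CC[C@]1(C=CC(=O)C2(OCCO2)C1)C(Br)C(=O)OC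
F5 | step 12 | arylzinc bromide from 6 | COCOc1ccc(COCc2ccc(OC)cc2)c([Zn]Br)c1C(=O)OC
F6 | step 16 | C4-methylated Δ5(6)-ene diester from 26 (1-en-3-one retained) | C[Si](C)(C)C#CC[C@]23CC4(OCCO4)C(=O)C[C@H]2[C@]1(COCc4ccc(OC)cc4)C=CC(=O)[C@@](C)(C(=O)OC)C1=C3C(=O)OC
F7 | step 16 | 1,2-dihydro derivative of F6 | C[Si](C)(C)C#CC[C@]23CC4(OCCO4)C(=O)C[C@H]2[C@]1(COCc4ccc(OC)cc4)CCC(=O)[C@@](C)(C(=O)OC)C1=C3C(=O)OC
F8 | step 18 | 3,12-diol from 28 (carbinol epimers) | C[Si](C)(C)C#CC[C@]23CC4(OCCO4)C(O)C[C@H]2[C@]1(COCc4ccc(OC)cc4)CCC(O)[C@@](C)(C(=O)OC)[C@H]1[C@H]3C(=O)OC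
F9 | step 18 | 3,12-bis(O-phenyl thionocarbonate) of F8 | C[Si](C)(C)C#CC[C@]23CC4(OCCO4)C(OC(=S)Oc4ccccc4)C[C@H]2[C@]1(COCc4ccc(OC)cc4)CCC(OC(=S)Oc4ccccc4)[C@@](C)(C(=O)OC)[C@H]1[C@H]3C(=O)OC
F10 | step 22 | 19,20-lactone from 34 (13-hydroxy, 7-methyl ester) | C=C1C[C@]23C[C@@]1(O)CC[C@H]2[C@]1(CO5)CCC[C@@](C)(C5=O)[C@H]1[C@@H]3C(=O)OC
F11 | step 22 | dipotassium 13,20-dihydroxy 7,19-dicarboxylate (opened lactone) | C=C1C[C@]23C[C@@]1(O)CC[C@H]2[C@]1(CO)CCC[C@@](C)(C(=O)[O-])[C@H]1[C@@H]3C(=O)[O-].[K+].[K+]
A1 | alternative 1 | tetracyclic 13-hydroxy tetraester (allyl ester at C17, methyl esters at C7, C19, C20) | C=CCOC(=O)[C@@H]1C[C@]23C[C@@]1(O)CC[C@H]2[C@]1(C(=O)OC)CCC[C@@](C)(C(=O)OC)[C@H]1[C@@H]3C(=O)OC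
A2 | alternative 2 | trans-fused ring A/B diketo triester | COC(=O)[C@@]12CCC(=O)[C@@H](C(=O)OC(C)(C)C)[C@H]1[C@H](C(=O)OC)CC2=O
A3 | alternative 3 | 13-hydroxy-16-ene C20-gibberellin with C20 as methyl, 7,19-dimethyl ester (number 53 of the A series, as dimethyl ester) | C=C1C[C@]23C[C@@]1(O)CC[C@H]2[C@]1(C)CCC[C@@](C)(C(=O)OC)[C@H]1[C@@H]3C(=O)OC
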